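A direct plan would dichloromethylate 2-fluoro-4-methoxy-1-nitrobenzene A1 with the trichloromethyl anion, hydrolyse the product to 3-fluoro-5-methoxy-2-nitrobenzaldehyde A2 and displace its fluoride with prenol to give 5-methoxy-3-[(3-methylbut-2-en-1-yl)oxy]-2-nitrobenzaldehyde A3 before the nitro group is displaced by methyl 2,6-dihydroxy-4-methylbenzoate A4 and the aldehyde reduced, so that ring B would be the electrophile and the diaryl ether would be closed last by nucleophilic aromatic substitution.
Weakest would be the nitro displacement on A3 by A4 that forms the diaryl ether: the carbon attacked is para to OMe and ortho to O-prenyl, flanked by two ortho groups, and the nucleophile is the chelated phenoxide of a symmetrical resorcinol, so mono-arylation would rest on chelation alone, hot in DMSO beside a free aldehyde and liberated nitrite.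
Weak would also be the fluoride displacement on A2 by an allylic alkoxide, which runs next to a non-enolisable aldehyde and a nitro group that is itself a leaving group.
Weak, too, would be the cryogenic addition of the short-lived trichloromethyl anion to A1 (collapse to dichlorocarbene, attack at C–F), which spends two steps on a one-carbon handle.

**Retrosynthetic overview**
Ring A (the benzoate ring: C1 CO2Me, C2 OH, C3 H, C4 CH3, C5 H, C6 O-aryl) would be built, not bought: C1, C6, C5 and C4 come from C3–C6 of a 2-pyranone, C2 and C3 from a ketene bis-silyl acetal. The key step forms C1–C2 and C3–C4 and expels the lactone bridge as CO2.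
The aryl–O–C6 bond would be made before ring A exists, as a vinylogous ester, by addition–elimination of the ring B phenol to a 4-chloro-2-pyranone at room temperature. No substitution on a deactivated nitroarene and no mono-arylation of a symmetrical resorcinol is needed, because the two oxygens of ring A differ from the start.
Ring B would be used as a nucleophilic phenol made from a bromosalicylaldehyde (hydroxylation, selective prenylation, reduction); its hydroxymethyl group is carried as a silyl ether that falls in the work-up of the key step.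
Order of ring events: ring B from the starting material, the pyranone from dimethyl malonate and diketene, ring A last from the pyranone.

Key step: step 9

Assumption: the bromosalicylaldehyde of step 1, diketene and trimethylsilyl acetate are taken as commercial; the bridged cycloadduct of the key step is a transient racemate, so no stereochemistry has to be controlled.

**Step 1**
Reactants: 1 3-bromo-2-hydroxy-5-methoxybenzaldehyde
Product: 2 2,3-dihydroxy-5-methoxybenzaldehyde
Conditions: NaOH (8% aq.), Cu powder (cat.), reflux, N2; then HCl to pH 2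
Reagents that add atoms: sodium hydroxide, [Na+].[OH-]
Why: Copper-mediated Ullmann-type hydroxylation of an aryl bromide ortho to a phenoxide (the classical conversion of an ortho-bromophenol into a catechol), in which the aldehyde, as part of the phenoxide, is deactivated towards Cannizzaro disproportionation.

**Step 2**
Reactants: 2 2,3-dihydroxy-5-methoxybenzaldehyde; 3 1-bromo-3-methylbut-2-ene (prenyl bromide)
Product: 4 2-hydroxy-5-methoxy-3-[(3-methylbut-2-en-1-yl)oxy]benzaldehyde
Conditions: NaH (2.1 equiv), DMSO, 20 °C; then 3 (1.0 equiv), 20 °C; aq. NH4Cl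
Reagents that add atoms: 1-bromo-3-methylbut-2-ene, CC(C)=CCBr
Why: Williamson ether synthesis on the dianion: the 2-phenoxide is delocalized into the formyl group and held in a sodium chelate, so the more basic 3-phenoxide attacks the primary allylic bromide (SN2) and the prenyl group should go to O-3.

**Step 3**
Reactants: 4 2-hydroxy-5-methoxy-3-[(3-methylbut-2-en-1-yl)oxy]benzaldehyde
Product: 5 2-(hydroxymethyl)-4-methoxy-6-[(3-methylbut-2-en-1-yl)oxy]phenol
Conditions: NaBH4 (1 equiv), MeOH, 0 °C; aq. NH4Cl
Reagents that add atoms: none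
Why: Borohydride reduction of an aromatic aldehyde to the benzylic alcohol; the alkene and the aryl ethers are inert, and the near-neutral work-up avoids ortho-quinone methide formation from the salicyl alcohol.

**Step 4**
Reactants: 5 2-(hydroxymethyl)-4-methoxy-6-[(3-methylbut-2-en-1-yl)oxy]phenol; 6 tert-butyl(chloro)dimethylsilane
Product: 7 2-({[tert-butyl(dimethyl)silyl]oxy}methyl)-4-methoxy-6-[(3-methylbut-2-en-1-yl)oxy]phenol
Conditions: 6 (1.05 equiv), imidazole (2 equiv), CH2Cl2, 0 °C
Reagents that add atoms: tert-butyl(chloro)dimethylsilane, CC(C)(C)[Si](C)(C)Cl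
Why: Chemoselective silyl ether formation: the unhindered primary benzylic alcohol should react faster than the phenol, which is hydrogen-bonded and flanked by two ortho substituents.

**Step 5**
Reactants: 8 dimethyl malonate; 9 diketene (4-methylideneoxetan-2-one)
Product: 11 methyl 4-hydroxy-6-methyl-2-oxo-2H-pyran-3-carboxylate, via acetoacetylmalonate 10 (not isolated)
Conditions: NaH (1.05 equiv), THF, 0 °C; 9 (1.1 equiv), 0 °C to 20 °C; then reflux; aq. HCl to pH 1
Reagents that add atoms: diketene, C=C1CC(=O)O1
Why: C-acylation of the malonate enolate by diketene (opening of the β-lactone at the acyl carbon) gives 10, whose ketone enol oxygen closes onto one ester (6-exo-trig lactonization with loss of methanol) to the 4-hydroxy-2-pyranone.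

**Step 6**
Reactants: 11 methyl 4-hydroxy-6-methyl-2-oxo-2H-pyran-3-carboxylate
Product: 12 methyl 4-chloro-6-methyl-2-oxo-2H-pyran-3-carboxylate
Conditions: (COCl)2 (1.5 equiv), DMF (cat.), CH2Cl2, 0 °C to reflux
Reagents that add atoms: oxalyl chloride, O=C(Cl)C(Cl)=O
Why: Vilsmeier-type deoxychlorination of a vinylogous carboxylic acid (chloroiminium activation of the enol oxygen, then addition–elimination by chloride), the usual way from a 4-hydroxy-2-pyranone to its vinylogous acid chloride.

**Step 7**
Reactants: 7 2-({[tert-butyl(dimethyl)silyl]oxy}methyl)-4-methoxy-6-[(3-methylbut-2-en-1-yl)oxy]phenol; 12 methyl 4-chloro-6-methyl-2-oxo-2H-pyran-3-carboxylate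
Product: 13 methyl 4-{2-({[tert-butyl(dimethyl)silyl]oxy}methyl)-4-methoxy-6-[(3-methylbut-2-en-1-yl)oxy]phenoxy}-6-methyl-2-oxo-2H-pyran-3-carboxylate
Conditions: K2CO3 (1.5 equiv), MeCN, 0 °C to 20 °C
Reagents that add atoms: methyl 4-chloro-6-methyl-2-oxo-2H-pyran-3-carboxylate, COC(=O)C1=C(Cl)C=C(C)OC1=O
Why: Addition–elimination (vinylogous acyl substitution) at C4 of the pyranone, which is β to both the lactone and the ester carbonyl and carries chloride as nucleofuge, so the phenoxide should attack there at room temperature while the silyl ether, the alkene and the ester stay untouched.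

**Step 8**
Reactants: 14 trimethylsilyl acetate; 15 chlorotrimethylsilane
Product: 16 1,1-bis[(trimethylsilyl)oxy]ethene (ketene bis(trimethylsilyl) acetal)
Conditions: LiN(i-Pr)2 (1.05 equiv), THF, −78 °C; 15 (1.1 equiv), −78 °C to 20 °C; filtration, distillation
Reagents that add atoms: chlorotrimethylsilane, C[Si](C)(C)Cl
Why: O-silylation of the lithium enolate of a silyl ester at low temperature (silyl ketene acetal formation), the volatile product being freed from LiCl by filtration and distillation.

**Step 9**
Reactants: 13 methyl 4-{2-({[tert-butyl(dimethyl)silyl]oxy}methyl)-4-methoxy-6-[(3-methylbut-2-en-1-yl)oxy]phenoxy}-6-methyl-2-oxo-2H-pyran-3-carboxylate; 16 1,1-bis[(trimethylsilyl)oxy]ethene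
Product: 20 methyl 2-hydroxy-6-{2-(hydroxymethyl)-4-methoxy-6-[(3-methylbut-2-en-1-yl)oxy]phenoxy}-4-methylbenzoate, via bicyclic lactone cycloadduct 17 (not isolated), via cyclohexadiene bis-silyl ketal 18 (not isolated), via bis-silyl diaryl ether 19 (not isolated)
Conditions: 16 (4 equiv), toluene (1 M), 110 °C, sealed tube, Ar; concentrate; then Bu4NF (3 equiv), AcOH (3 equiv), THF, 0 °C to 20 °C
Reagents that add atoms: 1,1-bis[(trimethylsilyl)oxy]ethene, C=C(O[Si](C)(C)C)O[Si](C)(C)C
Why: Inverse-electron-demand Diels–Alder reaction, cycloreversion and aromatization in one pot: the electron-poor diene C3=C4–C5=C6 of pyranone 13 takes up the electron-rich alkene 16 in an intermolecular (4+2) cycloaddition that forms C1–C2 and C3–C4 of ring A and gives the bridged lactone 17 (racemic, transient). Retro-(4+2) loss of CO2 from 17 opens the lactone bridge to cyclohexadiene 18, 1,2-elimination of trimethylsilanol makes the benzene ring of 19, and fluoride then frees the phenol and the hydroxymethyl group (any 18 left over would collapse to the same phenol through its ketone). The closest known reaction type is the thermal aryl annulation of 3-methoxycarbonyl-2-pyranones by 1,1-dimethoxyethene, which gives 2-methoxybenzoates. The regiochemistry needed, CH2 of 16 to C6 and the dioxygenated carbon to C3, follows from the polarization of both partners (C6 of 13 is the vinylogous acceptor position of both carbonyl groups, CH2 of 16 the nucleophilic terminus), so the hydroxyl ends up ortho to the ester and the aryloxy group on the other ortho carbon by construction. The prenyl alkene is unactivated and no partner for the pyranone, 110 °C lies below the range of the aromatic Claisen rearrangement of the prenyl ether, and no stereocentre is left in 20.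

**Compound list**
1 | 3-bromo-2-hydroxy-5-methoxybenzaldehyde | COc1cc(Br)c(O)c(C=O)c1 | starting material
2 | 2,3-dihydroxy-5-methoxybenzaldehyde | COc1cc(O)c(O)c(C=O)c1 | intermediate
3 | 1-bromo-3-methylbut-2-ene (prenyl bromide) | CC(C)=CCBr | starting material
4 | 2-hydroxy-5-methoxy-3-[(3-methylbut-2-en-1-yl)oxy]benzaldehyde | COc1cc(OCC=C(C)C)c(O)c(C=O)c1 | intermediate
5 | 2-(hydroxymethyl)-4-methoxy-6-[(3-methylbut-2-en-1-yl)oxy]phenol | COc1cc(OCC=C(C)C)c(O)c(CO)c1 | intermediate
6 | tert-butyl(chloro)dimethylsilane | CC(C)(C)[Si](C)(C)Cl | starting material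
7 | 2-({[tert-butyl(dimethyl)silyl]oxy}methyl)-4-methoxy-6-[(3-methylbut-2-en-1-yl)oxy]phenol | COc1cc(OCC=C(C)C)c(O)c(CO[Si](C)(C)C(C)(C)C)c1 | intermediate
8 | dimethyl malonate | COC(=O)CC(=O)OC | starting material
9 | diketene (4-methylideneoxetan-2-one) | C=C1CC(=O)O1 | starting material
10 | dimethyl 2-(3-oxobutanoyl)propanedioate (formed as its sodium enolate) | COC(=O)C(C(=O)OC)C(=O)CC(C)=O | intermediate (not isolated)
11 | methyl 4-hydroxy-6-methyl-2-oxo-2H-pyran-3-carboxylate | COC(=O)C1=C(O)C=C(C)OC1=O | intermediate
12 | methyl 4-chloro-6-methyl-2-oxo-2H-pyran-3-carboxylate | COC(=O)C1=C(Cl)C=C(C)OC1=O | intermediate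
13 | methyl 4-{2-({[tert-butyl(dimethyl)silyl]oxy}methyl)-4-methoxy-6-[(3-methylbut-2-en-1-yl)oxy]phenoxy}-6-methyl-2-oxo-2H-pyran-3-carboxylate | COC(=O)C1=C(Oc2c(CO[Si](C)(C)C(C)(C)C)cc(OC)cc2OCC=C(C)C)C=C(C)OC1=O | intermediate
14 | trimethylsilyl acetate | CC(=O)O[Si](C)(C)C | starting material
15 | chlorotrimethylsilane | C[Si](C)(C)Cl | starting material
16 | 1,1-bis[(trimethylsilyl)oxy]ethene | C=C(O[Si](C)(C)C)O[Si](C)(C)C | intermediate
17 | methyl 5-{2-({[tert-butyl(dimethyl)silyl]oxy}methyl)-4-methoxy-6-[(3-methylbut-2-en-1-yl)oxy]phenoxy}-1-methyl-3-oxo-8,8-bis[(trimethylsilyl)oxy]-2-oxabicyclo[2.2.2]oct-5-ene-4-carboxylate (racemic, transient) | COC(=O)C12C(=O)OC(C)(CC1(O[Si](C)(C)C)O[Si](C)(C)C)C=C2Oc1c(CO[Si](C)(C)C(C)(C)C)cc(OC)cc1OCC=C(C)C | intermediate (not isolated)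
18 | methyl 2-{2-({[tert-butyl(dimethyl)silyl]oxy}methyl)-4-methoxy-6-[(3-methylbut-2-en-1-yl)oxy]phenoxy}-4-methyl-6,6-bis[(trimethylsilyl)oxy]cyclohexa-1,3-diene-1-carboxylate | COC(=O)C1=C(Oc2c(CO[Si](C)(C)C(C)(C)C)cc(OC)cc2OCC=C(C)C)C=C(C)CC1(O[Si](C)(C)C)O[Si](C)(C)C | intermediate (not isolated)
19 | methyl 2-{2-({[tert-butyl(dimethyl)silyl]oxy}methyl)-4-methoxy-6-[(3-methylbut-2-en-1-yl)oxy]phenoxy}-4-methyl-6-[(trimethylsilyl)oxy]benzoate | COC(=O)c1c(O[Si](C)(C)C)cc(C)cc1Oc1c(CO[Si](C)(C)C(C)(C)C)cc(OC)cc1OCC=C(C)C | intermediate (not isolated)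
20 | methyl 2-hydroxy-6-{2-(hydroxymethyl)-4-methoxy-6-[(3-methylbut-2-en-1-yl)oxy]phenoxy}-4-methylbenzoate | COC(=O)c1c(O)cc(C)cc1Oc1c(CO)cc(OC)cc1OCC=C(C)C | target

**Step count and risk**
Total steps: 9. Longest linear sequence: 6 (steps 1, 2, 3, 4, 7, 9).

Most likely to fail:

Step 9. The aryloxy donor at C4 may slow the cycloaddition. Conjugate addition–elimination of 16 at C4 with loss of the aryloxide, or thermal decomposition of the pyranone, could then take over. The fallback sets out from phenol 7 and gives up the ring construction for a carbon–oxygen coupling on the side of ring A. Ullmann coupling (CuI, picolinic acid, K3PO4, DMSO, 90 °C) with methyl 2-iodo-6-(methoxymethoxy)-4-methylbenzoate F1 should give methyl 2-{2-({[tert-butyl(dimethyl)silyl]oxy}methyl)-4-methoxy-6-[(3-methylbut-2-en-1-yl)oxy]phenoxy}-6-(methoxymethoxy)-4-methylbenzoate F2. Dilute HCl in MeOH at 20 °C should then remove the methoxymethyl and the silyl group and come back to the route at target 20.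

Step 7. The doubly ortho-substituted phenoxide of 7, shielded by the silyloxymethyl group, may add slowly. Opening of the pyranone at C6 or C2, hydrolysis of the vinylogous acid chloride, or silyl migration from the benzylic oxygen to the phenoxide could then compete. The fallback sets out from aldehyde 4, whose phenoxide is smaller, less basic and carries no silyl group, and moves the reduction to the end. With 12 (K2CO3, MeCN) it should give methyl 4-{2-formyl-4-methoxy-6-[(3-methylbut-2-en-1-yl)oxy]phenoxy}-6-methyl-2-oxo-2H-pyran-3-carboxylate F3. Cycloaddition with 16 as in step 9 at the lowest workable temperature and a KF/MeOH work-up should give methyl 2-{2-formyl-4-methoxy-6-[(3-methylbut-2-en-1-yl)oxy]phenoxy}-6-hydroxy-4-methylbenzoate F4. NaBH4 in MeOH at 0 °C should reduce only the aldehyde and come back at target 20.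

Step 1. In hot aqueous NaOH the catechol formed is prone to air oxidation, the aldehyde to Cannizzaro disproportionation, and protodebromination may compete. The fallback sets out from prenyl bromide 3 and fixes the oxygen pattern of ring B by the choice of starting material. Williamson alkylation of commercial 2-hydroxy-4-methoxybenzaldehyde F5 (K2CO3, DMF) should give 4-methoxy-2-[(3-methylbut-2-en-1-yl)oxy]benzaldehyde F6. Dakin-type oxidation (30% H2O2, B(OH)3, cat. H2SO4, THF, 20 °C), which leaves the alkene alone, should give 4-methoxy-2-[(3-methylbut-2-en-1-yl)oxy]phenol F7. Magnesium-mediated ortho-formylation (MgCl2, Et3N, paraformaldehyde, MeCN, reflux) at the only free ortho position comes back to the route at 4, so steps 1 and 2 are both bypassed.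

**Further compounds**
F1 | step 9 | methyl 2-iodo-6-(methoxymethoxy)-4-methylbenzoate | COCOc1cc(C)cc(I)c1C(=O)OC
F2 | step 9 | methyl 2-{2-({[tert-butyl(dimethyl)silyl]oxy}methyl)-4-methoxy-6-[(3-methylbut-2-en-1-yl)oxy]phenoxy}-6-(methoxymethoxy)-4-methylbenzoate | COCOc1cc(C)cc(Oc2c(CO[Si](C)(C)C(C)(C)C)cc(OC)cc2OCC=C(C)C)c1C(=O)OC
F3 | step 7 | methyl 4-{2-formyl-4-methoxy-6-[(3-methylbut-2-en-1-yl)oxy]phenoxy}-6-methyl-2-oxo-2H-pyran-3-carboxylate | COC(=O)C1=C(Oc2c(C=O)cc(OC)cc2OCC=C(C)C)C=C(C)OC1=O
F4 | step 7 | methyl 2-{2-formyl-4-methoxy-6-[(3-methylbut-2-en-1-yl)oxy]phenoxy}-6-hydroxy-4-methylbenzoate | COC(=O)c1c(O)cc(C)cc1Oc1c(C=O)cc(OC)cc1OCC=C(C)C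
F5 | step 1 | 2-hydroxy-4-methoxybenzaldehyde | COc1ccc(C=O)c(O)c1
F6 | step 1 | 4-methoxy-2-[(3-methylbut-2-en-1-yl)oxy]benzaldehyde | COc1ccc(C=O)c(OCC=C(C)C)c1
F7 | step 1 | 4-methoxy-2-[(3-methylbut-2-en-1-yl)oxy]phenol | COc1ccc(O)c(OCC=C(C)C)c1
A1 | direct plan | 2-fluoro-4-methoxy-1-nitrobenzene | COc1ccc([N+](=O)[O-])c(F)c1
A2 | direct plan | 3-fluoro-5-methoxy-2-nitrobenzaldehyde | COc1cc(F)c([N+](=O)[O-])c(C=O)c1
A3 | direct plan | 5-methoxy-3-[(3-methylbut-2-en-1-yl)oxy]-2-nitrobenzaldehyde | COc1cc(OCC=C(C)C)c([N+](=O)[O-])c(C=O)c1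
A4 | direct plan | methyl 2,6-dihydroxy-4-methylbenzoate | COC(=O)c1c(O)cc(C)cc1O
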